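## Retrosynthetic overview
1. The C6–prenyl bond is made last: target 20 comes from the 7-O-prenyl ether 18 by a palladium-catalysed O-to-C prenyl shift (new step), and 18 comes from isocaviunin 16 plus prenyl bromide 17.
2. 16 comes from its 5-O-methyl ether 14 by chelation-controlled demethylation. Ring C of 14 comes from deoxybenzoin 12 plus one carbon (C2) from DMF dimethyl acetal.
3. The C4–C4a bond joins ring A aryllithium 9 to ring B Weinreb amide 8. In 12 one ortho oxygen is OMe and the other is OH, so the ring closure has only one possible direction.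
4. Ring A arene 5 comes from 2-methoxyresorcinol 1 by MOM protection, sterically controlled C–H borylation/oxidation and O-methylation.
5. Ring order: rings A and B are bought as benzenes. Ring C (the pyranone) is the only ring formed, in step 7.

Assumption: the SMILES holds no stereocentre and no E/Z-stereogenic alkene, so the target is achiral and no enantiocontrol is needed; acid 6 is taken as a catalogue compound.

## Route

Step 1
Reactants: 1 2-methoxybenzene-1,3-diol (2-methoxyresorcinol)
Product: 2 2-methoxy-1,3-bis(methoxymethoxy)benzene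
Conditions: MOMCl (2.5 equiv), K2CO3 (4 equiv), acetone, 0 °C to reflux
Reagents that add atoms: chloromethyl methyl ether (MOMCl), COCCl
Why: Williamson-type O-alkylation of the two equivalent phenols gives base-stable acetals that survive the borylation and later direct the lithiation; no stereocentre is formed.

Step 2
Reactants: 2 2-methoxy-1,3-bis(methoxymethoxy)benzene
Product: 4 4-methoxy-3,5-bis(methoxymethoxy)phenol, via arylboronate 3 (not isolated)
Conditions: [Ir(OMe)(cod)]2 (1.5 mol %), 4,4'-di-tert-butyl-2,2'-bipyridine (3 mol %), B2pin2 (0.6 equiv), THF, 80 °C, sealed; then 30% H2O2, NaOH aq (1 equiv), 0 °C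
Reagents that add atoms: bis(pinacolato)diboron, CC1(C)OB(OC1(C)C)B1OC(C)(C)C(C)(C)O1 (boryl group of 3 only); hydrogen peroxide, OO (new oxygen of 4)
Why: Sterically governed iridium-catalysed aromatic C–H borylation reaches only C5, the one C–H without an ortho substituent, and boronate oxidation (aryl shift from boron to oxygen) then places the fourth oxygen para to the OMe group.

Step 3
Reactants: 4 4-methoxy-3,5-bis(methoxymethoxy)phenol
Product: 5 2,5-dimethoxy-1,3-bis(methoxymethoxy)benzene
Conditions: MeI (1.5 equiv), K2CO3 (2 equiv), acetone, reflux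
Reagents that add atoms: iodomethane, CI
Why: Williamson ether synthesis caps the unique oxygen (the later C5–O) as a methyl ether, which is stable to n-butyllithium and can later be removed selectively by carbonyl chelation.

Step 4
Reactants: 6 2-(2,4,5-trimethoxyphenyl)acetic acid
Product: 8 N-methoxy-N-methyl-2-(2,4,5-trimethoxyphenyl)acetamide, via acylimidazole 7 (not isolated)
Conditions: CDI (1.1 equiv), CH2Cl2, rt; then MeNH(OMe)·HCl (1.2 equiv), rt
Reagents that add atoms: 1,1'-carbonyldiimidazole, O=C(n1ccnc1)n1ccnc1 (imidazolyl group of 7 only); N,O-dimethylhydroxylamine hydrochloride, CNOC.Cl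
Why: CDI activation followed by aminolysis is a standard neutral Weinreb amide formation that leaves the electron-rich arene untouched.

Step 5
Reactants: 5 2,5-dimethoxy-1,3-bis(methoxymethoxy)benzene; 8 N-methoxy-N-methyl-2-(2,4,5-trimethoxyphenyl)acetamide
Product: 11 1-[3,6-dimethoxy-2,4-bis(methoxymethoxy)phenyl]-2-(2,4,5-trimethoxyphenyl)ethan-1-one, via aryllithium 9 (not isolated), via lithium hemiaminal adduct 10 (not isolated)
Conditions: 5, n-BuLi (1.05 equiv), THF, 0 °C, 1 h; then 8, −78 to −20 °C; then H2O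
Reagents that add atoms: n-butyllithium, [Li]CCCC (lithium of 9 and 10 only)
Why: Directed ortho-metalation (the two remaining ring hydrogens are equivalent, each between an OMOM and an OMe donor) is followed by Weinreb ketone synthesis, where chelated adduct 10 prevents over-addition and its racemic carbinol centre is lost on collapse to the ketone.

Step 6
Reactants: 11 1-[3,6-dimethoxy-2,4-bis(methoxymethoxy)phenyl]-2-(2,4,5-trimethoxyphenyl)ethan-1-one
Product: 12 1-(2,4-dihydroxy-3,6-dimethoxyphenyl)-2-(2,4,5-trimethoxyphenyl)ethan-1-one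
Conditions: HCl (1.25 M in MeOH), 45 °C
Reagents that add atoms: none
Why: Acid-catalysed transacetalisation to methanol removes both MOM groups while the aryl methyl ethers and the ketone are inert.

Step 7
Reactants: 12 1-(2,4-dihydroxy-3,6-dimethoxyphenyl)-2-(2,4,5-trimethoxyphenyl)ethan-1-one
Product: 14 7-hydroxy-5,8-dimethoxy-3-(2,4,5-trimethoxyphenyl)-4H-chromen-4-one, via enaminone 13 (not isolated)
Conditions: Me2NCH(OMe)2 (2 equiv), THF, 65 °C; then 1 M HCl, rt
Reagents that add atoms: N,N-dimethylformamide dimethyl acetal, COC(OC)N(C)C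
Why: Formamide-acetal condensation at the doubly activated CH2 gives enaminone 13, and addition–elimination by the only phenol ortho to the ketone (the other ortho oxygen is OMe) closes ring C, so only the 8-methoxy isoflavone can form.

Step 8
Reactants: 14 7-hydroxy-5,8-dimethoxy-3-(2,4,5-trimethoxyphenyl)-4H-chromen-4-one
Product: 16 isocaviunin [5,7-dihydroxy-8-methoxy-3-(2,4,5-trimethoxyphenyl)-4H-chromen-4-one], via boron chelate 15 (not isolated)
Conditions: BCl3 (2.5 equiv, 1 M in CH2Cl2), CH2Cl2, −78 to 0 °C; then H2O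
Reagents that add atoms: boron trichloride, ClB(Cl)Cl (BCl2 group of 15 only)
Why: In this chelation-controlled Lewis-acid ether cleavage, boron bound to the C4 carbonyl reaches only the peri 5-OMe through a six-membered chelate, so the 8-OMe and the three ring B ethers survive at or below 0 °C.

Step 9
Reactants: 16 isocaviunin; 17 1-bromo-3-methylbut-2-ene (prenyl bromide)
Product: 18 5-hydroxy-8-methoxy-7-[(3-methylbut-2-en-1-yl)oxy]-3-(2,4,5-trimethoxyphenyl)-4H-chromen-4-one (7-O-prenylisocaviunin)
Conditions: 17 (1.05 equiv), K2CO3 (1.2 equiv), acetone, reflux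
Reagents that add atoms: 1-bromo-3-methylbut-2-ene (17), CC(C)=CCBr
Why: Williamson ether synthesis is selective for the acidic 7-OH because the 5-OH is held in a hydrogen bond to the C4 carbonyl.

Step 10
Reactants: 18 7-O-prenylisocaviunin
Product: 20 6-prenylisocaviunin [5,7-dihydroxy-8-methoxy-6-(3-methylbut-2-en-1-yl)-3-(2,4,5-trimethoxyphenyl)-4H-chromen-4-one], via dienone tautomer 19 (not isolated)
Conditions: Pd2(dba)3 (2.5 mol %), Xantphos [4,5-bis(diphenylphosphino)-9,9-dimethylxanthene] (6 mol %), degassed toluene (0.05 M), 90 °C, sealed tube, argon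
Reagents that add atoms: none
Why: Proposed new method: a formal [1,3] O-to-C prenyl shift catalysed by zerovalent palladium; the wide-bite-angle Xantphos complex ionises the allylic C–O bond of 18 (the 7-phenoxide is a vinylogous carboxylate, pKa about 7, hence an acetate-like leaving group) to a (1,1-dimethylallyl)palladium cation/phenoxide ion pair; recombination at oxygen is reversible, whereas attack of C6, the only free ring A carbon, on the unhindered CH2 terminus gives dienone 19, whose racemic C6 centre is erased by irreversible tautomerisation, so the equilibrium drains to the linear 6-prenyl phenol 20 with exactly one prenyl unit per molecule; ring B cannot compete because only the phenoxide-bearing ring is nucleophilic in this acid-free medium, 90 °C is far below the thermal Claisen threshold that would give the reverse-prenyl isomer, and the sealed tube keeps any isoprene lost by β-hydride elimination available for palladium hydride re-addition; the closest known reaction types are Tsuji–Trost C-allylation of naphthols and phloroglucinols and the palladium-catalysed O-to-C rearrangement of allyl enol ethers, and to my knowledge neither has been shown on prenyl aryl ethers of chromone-fused resorcinols.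

## Compound list
1 | 2-methoxybenzene-1,3-diol | COc1c(O)cccc1O | starting material
2 | 2-methoxy-1,3-bis(methoxymethoxy)benzene | COCOc1cccc(OCOC)c1OC | intermediate
3 | 2-[4-methoxy-3,5-bis(methoxymethoxy)phenyl]-4,4,5,5-tetramethyl-1,3,2-dioxaborolane | COCOc1cc(B2OC(C)(C)C(C)(C)O2)cc(OCOC)c1OC | intermediate
4 | 4-methoxy-3,5-bis(methoxymethoxy)phenol | COCOc1cc(O)cc(OCOC)c1OC | intermediate
5 | 2,5-dimethoxy-1,3-bis(methoxymethoxy)benzene | COCOc1cc(OC)cc(OCOC)c1OC | intermediate
6 | 2-(2,4,5-trimethoxyphenyl)acetic acid | COc1cc(OC)c(CC(=O)O)cc1OC | starting material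
7 | 1-(1H-imidazol-1-yl)-2-(2,4,5-trimethoxyphenyl)ethan-1-one | COc1cc(OC)c(CC(=O)n2ccnc2)cc1OC | intermediate
8 | N-methoxy-N-methyl-2-(2,4,5-trimethoxyphenyl)acetamide | COc1cc(OC)c(CC(=O)N(C)OC)cc1OC | intermediate
9 | [3,6-dimethoxy-2,4-bis(methoxymethoxy)phenyl]lithium | [Li]c1c(OC)cc(OCOC)c(OC)c1OCOC | intermediate
10 | lithium 1-[3,6-dimethoxy-2,4-bis(methoxymethoxy)phenyl]-1-[methoxy(methyl)amino]-2-(2,4,5-trimethoxyphenyl)ethan-1-olate (racemic, transient) | [Li+].COCOc1cc(OC)c(C([O-])(Cc2cc(OC)c(OC)cc2OC)N(C)OC)c(OCOC)c1OC | intermediate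
11 | 1-[3,6-dimethoxy-2,4-bis(methoxymethoxy)phenyl]-2-(2,4,5-trimethoxyphenyl)ethan-1-one | COCOc1cc(OC)c(C(=O)Cc2cc(OC)c(OC)cc2OC)c(OCOC)c1OC | intermediate
12 | 1-(2,4-dihydroxy-3,6-dimethoxyphenyl)-2-(2,4,5-trimethoxyphenyl)ethan-1-one | COc1cc(O)c(OC)c(O)c1C(=O)Cc1cc(OC)c(OC)cc1OC | intermediate
13 | 3-(dimethylamino)-1-(2,4-dihydroxy-3,6-dimethoxyphenyl)-2-(2,4,5-trimethoxyphenyl)prop-2-en-1-one (alkene geometry not defined, transient) | COc1cc(O)c(OC)c(O)c1C(=O)C(=CN(C)C)c1cc(OC)c(OC)cc1OC | intermediate
14 | 7-hydroxy-5,8-dimethoxy-3-(2,4,5-trimethoxyphenyl)-4H-chromen-4-one | COc1cc(OC)c(-c2coc3c(OC)c(O)cc(OC)c3c2=O)cc1OC | intermediate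
15 | 5-(dichloroboryloxy)-7-hydroxy-8-methoxy-3-(2,4,5-trimethoxyphenyl)-4H-chromen-4-one (boron chelated by the C4 carbonyl, drawn at the 5-oxygen only) | COc1cc(OC)c(-c2coc3c(OC)c(O)cc(OB(Cl)Cl)c3c2=O)cc1OC | intermediate
16 | isocaviunin, 5,7-dihydroxy-8-methoxy-3-(2,4,5-trimethoxyphenyl)-4H-chromen-4-one | COc1cc(OC)c(-c2coc3c(OC)c(O)cc(O)c3c2=O)cc1OC | intermediate
17 | 1-bromo-3-methylbut-2-ene | CC(C)=CCBr | starting material
18 | 5-hydroxy-8-methoxy-7-[(3-methylbut-2-en-1-yl)oxy]-3-(2,4,5-trimethoxyphenyl)-4H-chromen-4-one | COc1cc(OC)c(-c2coc3c(OC)c(OCC=C(C)C)cc(O)c3c2=O)cc1OC | intermediate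
19 | 5-hydroxy-8-methoxy-6-(3-methylbut-2-en-1-yl)-3-(2,4,5-trimethoxyphenyl)-6H-chromene-4,7-dione (racemic at C6, transient) | COc1cc(OC)c(C2=COC3=C(OC)C(=O)C(CC=C(C)C)C(O)=C3C2=O)cc1OC | intermediate
20 | 6-prenylisocaviunin, 5,7-dihydroxy-8-methoxy-6-(3-methylbut-2-en-1-yl)-3-(2,4,5-trimethoxyphenyl)-4H-chromen-4-one (achiral) | COc1cc(OC)c(-c2coc3c(OC)c(O)c(CC=C(C)C)c(O)c3c2=O)cc1OC | target

## Step count and risks
Total step count: 10. Longest linear sequence: 9 steps (steps 1, 2, 3, 5, 6, 7, 8, 9, 10, from 1). Step 4 is the one-step side branch.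

**First risk: step 10, the proposed new step.**
- Failure modes:
  - Ionisation of the trisubstituted allyl ether may be slow.
  - β-Hydride loss may give isoprene and 16.
  - A second, dearomatising prenylation at C6 may occur.
- Fallback: this uses only known chemistry, sets out from 16 and comes back at 20. O-Allylation of the 7-OH with allyl bromide and K2CO3 in acetone gives 7-O-allylisocaviunin F1. Thermal aromatic Claisen rearrangement in N,N-diethylaniline at 200 °C delivers the allyl group to C6, because C8 is blocked, and gives 6-allylisocaviunin F2. Olefin cross-metathesis with excess 2-methylbut-2-ene and the second-generation Grubbs catalyst RuCl2(=CHPh)(PCy3)(H2IMes) in CH2Cl2 at 40 °C converts the allyl group into the prenyl group of 20.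

**Second risk: step 5.**
- Failure mode: the hindered aryllithium 9 may deprotonate the benzylic CH2 of amide 8 instead of adding to it.
- Fallback: this replaces nucleophilic arene acylation with electrophilic acylation, sets out from 5 and comes back at 12. HCl in MeOH removes both MOM groups to give 2,5-dimethoxybenzene-1,3-diol F3, whose two free ring positions are equivalent. Friedel–Crafts acylation with acid 6 in neat BF3·OEt2 at 80 °C then gives 12 directly, so 8 to 11 are not needed.

**Third risk: step 7.**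
- Failure modes: the deoxybenzoin is crowded on both sides of the CH2, and the free 4-OH (the later 7-OH) can be O-methylated by the acetal.
- Fallback: this closes ring C before ring B is attached, sets out from 5 and comes back at 14.
  - Aryllithium 9 is quenched with N-methoxy-N-methylacetamide to give 1-[3,6-dimethoxy-2,4-bis(methoxymethoxy)phenyl]ethan-1-one F4.
  - Catalytic I2 in MeOH at rt removes only the MOM group next to the carbonyl, giving 1-[2-hydroxy-3,6-dimethoxy-4-(methoxymethoxy)phenyl]ethan-1-one F5.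
  - Me2NCH(OMe)2 at 90 °C gives (E)-3-(dimethylamino)-1-[2-hydroxy-3,6-dimethoxy-4-(methoxymethoxy)phenyl]prop-2-en-1-one F6.
  - I2 in CHCl3 effects iodocyclisation to 3-iodo-5,8-dimethoxy-7-(methoxymethoxy)-4H-chromen-4-one F7.
  - Suzuki–Miyaura coupling with commercial 2,4,5-trimethoxyphenylboronic acid (Pd(PPh3)4, Na2CO3, DME/H2O, 80 °C) gives 5,8-dimethoxy-7-(methoxymethoxy)-3-(2,4,5-trimethoxyphenyl)-4H-chromen-4-one F8.
  - HCl in MeOH frees the 7-OH to give 14.

## Further compounds
F1 | step 10 | 7-O-allylisocaviunin, 7-(allyloxy)-5-hydroxy-8-methoxy-3-(2,4,5-trimethoxyphenyl)-4H-chromen-4-one | COc1cc(OC)c(-c2coc3c(OC)c(OCC=C)cc(O)c3c2=O)cc1OC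
F2 | step 10 | 6-allylisocaviunin, 6-allyl-5,7-dihydroxy-8-methoxy-3-(2,4,5-trimethoxyphenyl)-4H-chromen-4-one | COc1cc(OC)c(-c2coc3c(OC)c(O)c(CC=C)c(O)c3c2=O)cc1OC
F3 | step 5 | 2,5-dimethoxybenzene-1,3-diol | COc1cc(O)c(OC)c(O)c1
F4 | step 7 | 1-[3,6-dimethoxy-2,4-bis(methoxymethoxy)phenyl]ethan-1-one | COCOc1cc(OC)c(C(C)=O)c(OCOC)c1OC
F5 | step 7 | 1-[2-hydroxy-3,6-dimethoxy-4-(methoxymethoxy)phenyl]ethan-1-one | COCOc1cc(OC)c(C(C)=O)c(O)c1OC
F6 | step 7 | (E)-3-(dimethylamino)-1-[2-hydroxy-3,6-dimethoxy-4-(methoxymethoxy)phenyl]prop-2-en-1-one | COCOc1cc(OC)c(C(=O)/C=C/N(C)C)c(O)c1OC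
F7 | step 7 | 3-iodo-5,8-dimethoxy-7-(methoxymethoxy)-4H-chromen-4-one | COCOc1cc(OC)c2c(=O)c(I)coc2c1OC
F8 | step 7 | 5,8-dimethoxy-7-(methoxymethoxy)-3-(2,4,5-trimethoxyphenyl)-4H-chromen-4-one | COCOc1cc(OC)c2c(=O)c(-c3cc(OC)c(OC)cc3OC)coc2c1OC
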